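**Strategy.** Each benzene ring is cut into a four-carbon and a two-carbon piece. C3–C4–C5–C6, with the adjacent oxygens on C4 and C5, is a 2,3-dioxygenated butadiene. C1–C2, carrying the benzylic CH2–O–CH2 linker on C1, is one alkyne of dipropargyl ether. A twofold cobalt-catalysed [4+2] cycloaddition of diyne bis(boronate) 5 with two molecules of bis(silyloxy)diene 8 forms C2–C3 and C6–C1 in both rings at once and leaves boron on C2 as the handle for the first bromine. The precursor is therefore an open-chain symmetric 1,6-diyne capped by two pinacolboryl groups. Aromatisation, ipso-bromination, directed C3 bromination and desilylation finish the synthesis.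

Key step: step 3

Remark: ring atoms are numbered as in the target name (C1 bears the CH2O arm, C2 and C3 the bromines, C4 and C5 the oxygens, C6 a hydrogen); the target has no stereocenter; in the twofold steps the half-converted species is treated as a transient and is numbered only in step 3, where stalling at that stage matters.

Step 1
Reactants: 1 dipropargyl ether; 2 2-isopropoxy-4,4,5,5-tetramethyl-1,3,2-dioxaborolane
Product: 5 bis[3-(4,4,5,5-tetramethyl-1,3,2-dioxaborolan-2-yl)prop-2-yn-1-yl] ether, via dilithium diacetylide 3 (not isolated), via dilithium bis(borate) 4 (not isolated)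
Conditions: n-BuLi (2.05 equiv), THF, -78 °C; then 2 (2.2 equiv), -78 °C; then HCl in Et2O (2.1 equiv), -78 °C to rt; LiCl filtered off, product used without chromatography
Reagents that add atoms: 2-isopropoxy-4,4,5,5-tetramethyl-1,3,2-dioxaborolane (2), CC(C)OB1OC(C)(C)C(C)(C)O1
Why: Borylation of lithium acetylides: both terminal alkyne C–H bonds are far more acidic than the propargylic CH2 groups, each acetylide adds to the borate ester to give a tetracoordinate borate, and anhydrous HCl removes isopropoxide to release the alkynyl pinacolboronate without protodeboronation.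

Step 2
Reactants: 6 butane-2,3-dione; 7 tert-butyldimethylsilyl trifluoromethanesulfonate
Product: 8 2,3-bis(tert-butyldimethylsilyloxy)buta-1,3-diene
Conditions: 7 (2.2 equiv), Et3N (3 equiv), CH2Cl2, 0 °C to rt; non-acidic work-up, distillation
Reagents that add atoms: tert-butyldimethylsilyl trifluoromethanesulfonate (7), CC(C)(C)[Si](C)(C)OS(=O)(=O)C(F)(F)F
Why: Soft enolisation (silyl enol ether formation with a silyl triflate and an amine base): each carbonyl is O-silylated and loses a proton from its only α-position, the methyl group, so the bis(enol ether) with two terminal methylene groups is the only possible product.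

Step 3
Reactants: 5 bis[3-(4,4,5,5-tetramethyl-1,3,2-dioxaborolan-2-yl)prop-2-yn-1-yl] ether; 8 2,3-bis(tert-butyldimethylsilyloxy)buta-1,3-diene
Product: 10 bis{[4,5-bis(tert-butyldimethylsilyloxy)-2-(4,4,5,5-tetramethyl-1,3,2-dioxaborolan-2-yl)cyclohexa-1,4-dien-1-yl]methyl} ether, via mono-cycloadduct 9 (not isolated)
Conditions: CoBr2(dppe) (10 mol%; dppe = 1,2-bis(diphenylphosphino)ethane), Zn powder (20 mol%), ZnI2 (20 mol%), 8 (3 equiv), CH2Cl2, rt, slow addition of 5; filtration through a short pad of deactivated silica
Reagents that add atoms: none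
Why: Zn reduces the divalent cobalt of CoBr2(dppe) to monovalent cobalt and ZnI2 strips halide, so that a cationic (dppe)Co fragment binds the diene η4 and one alkynyl boronate η2, couples them oxidatively to a trivalent-cobalt metallacycle and releases the cyclohexa-1,4-diene by reductive elimination, the same cycle then running at the remaining alkyne of mono-adduct 9. The closest known reaction type is the cobalt-catalysed neutral [4+2] cycloaddition of alkynyl pinacolboronates with 1,3-dienes, which also tolerates silyloxy-substituted butadienes. Each of the two six-membered rings closes intermolecularly as a [4+2] annulation in which diene carbons C3–C6 join alkyne carbons C1 and C2 through the new C2–C3 and C6–C1 bonds; neither ring is closed by cyclisation of a tether. No stereocenter is created, since every ring carbon of 10 is sp2 or CH2. The step needs chemoselectivity for [4+2] over alkyne cyclotrimerisation and over oxidative coupling of the tethered 1,6-diyne, as well as full conversion at both alkynes; the strongly binding diene in excess, the low standing concentration of 5, the chelating diphosphine that leaves room for just one diene and one alkyne, and the bulky boryl caps on both alkyne termini should secure this. Regiochemistry does not arise because the diene is twofold-symmetric, so boron necessarily ends on C2 next to the CH2O arm on C1.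

Step 4
Reactants: 10 bis{[4,5-bis(tert-butyldimethylsilyloxy)-2-(4,4,5,5-tetramethyl-1,3,2-dioxaborolan-2-yl)cyclohexa-1,4-dien-1-yl]methyl} ether
Product: 11 bis[4,5-bis(tert-butyldimethylsilyloxy)-2-(4,4,5,5-tetramethyl-1,3,2-dioxaborolan-2-yl)benzyl] ether
Conditions: DDQ (2.1 equiv), anhydrous toluene, 0 °C to rt; filtration through basic alumina
Reagents that add atoms: none
Why: Dehydrogenative aromatisation: DDQ abstracts hydride from a doubly allylic ring CH2 to give a silyloxy-stabilised cation that loses a proton to form the arene, which is much faster than attack on the benzylic ether when exactly one equivalent per ring is used without water, and the silyl enol ethers emerge as aryl silyl ethers at the catechol oxidation level.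

Step 5
Reactants: 11 bis[4,5-bis(tert-butyldimethylsilyloxy)-2-(4,4,5,5-tetramethyl-1,3,2-dioxaborolan-2-yl)benzyl] ether; 12 N-bromosuccinimide
Product: 13 bis[2-bromo-4,5-bis(tert-butyldimethylsilyloxy)benzyl] ether
Conditions: 12 (2.1 equiv), MeCN/CH2Cl2, 0 °C to rt, dark
Reagents that add atoms: N-bromosuccinimide (12), O=C1CCC(=O)N1Br
Why: Halodeboronation (electrophilic ipso-substitution of an electron-rich arylboronate by an N-halosuccinimide): C2 is para to the C5 oxygen and carries the electron-releasing C–B bond, so bromine should enter there and expel boron, which fixes the C2 bromine without any directing problem and under neutral conditions that spare the silyl ethers and the benzylic ether.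

Step 6
Reactants: 13 bis[2-bromo-4,5-bis(tert-butyldimethylsilyloxy)benzyl] ether; 14 1,2-dibromo-1,1,2,2-tetrachloroethane
Product: 16 bis[2,3-dibromo-4,5-bis(tert-butyldimethylsilyloxy)benzyl] ether, via dilithio arene 15 (not isolated)
Conditions: LiN(i-Pr)2 (commercial solution, 3 equiv), THF, -78 °C, short metalation time; then 14 (3.5 equiv), -78 °C to -40 °C; NH4Cl quench
Reagents that add atoms: 1,2-dibromo-1,1,2,2-tetrachloroethane (14), ClC(Cl)(Br)C(Cl)(Cl)Br
Why: Deprotonative ortho-metalation followed by electrophilic bromination: C3–H, flanked by bromine and the C4 silyloxy group and meta to the C5 oxygen, is the most acidic ring hydrogen (C6–H lies next to an alkyl group and far from bromine), lithium amides are known to metalate 3-bromoaryl ethers and silyl ethers at exactly this position, and at -78 °C the aryllithium should be captured by the positive-bromine donor before LiBr loss or O-to-C silyl shift.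

Step 7
Reactants: 16 bis[2,3-dibromo-4,5-bis(tert-butyldimethylsilyloxy)benzyl] ether
Product: 17 bis(2,3-dibromo-4,5-dihydroxybenzyl) ether
Conditions: Bu4NF (4.4 equiv), AcOH (6 equiv), THF, 0 °C, argon; work-up at pH 5
Reagents that add atoms: none
Why: Fluoride-induced desilylation of aryl silyl ethers, driven by the Si–F bond; the acetic acid buffer keeps the liberated phenols protonated, so the para-hydroxybenzyl ether cannot expel alkoxide through a quinone methide and the catechols are not oxidised by air.

**Compound list**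

1 | dipropargyl ether (3-(prop-2-yn-1-yloxy)prop-1-yne) | C#CCOCC#C | starting material
2 | 2-isopropoxy-4,4,5,5-tetramethyl-1,3,2-dioxaborolane | CC(C)OB1OC(C)(C)C(C)(C)O1 | starting material
3 | dilithium diacetylide of dipropargyl ether | [Li]C#CCOCC#C[Li] | intermediate (not isolated)
4 | dilithium bis(borate): both acetylide carbons bound to isopropoxy(pinacolato)borate centres | [Li+].[Li+].CC(C)O[B-]1(C#CCOCC#C[B-]2(OC(C)C)OC(C)(C)C(C)(C)O2)OC(C)(C)C(C)(C)O1 | intermediate (not isolated)
5 | bis[3-(4,4,5,5-tetramethyl-1,3,2-dioxaborolan-2-yl)prop-2-yn-1-yl] ether | CC1(C)OB(C#CCOCC#CB2OC(C)(C)C(C)(C)O2)OC1(C)C | intermediate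
6 | butane-2,3-dione | CC(=O)C(C)=O | starting material
7 | tert-butyldimethylsilyl trifluoromethanesulfonate | CC(C)(C)[Si](C)(C)OS(=O)(=O)C(F)(F)F | starting material
8 | 2,3-bis(tert-butyldimethylsilyloxy)buta-1,3-diene | C=C(O[Si](C)(C)C(C)(C)C)C(=C)O[Si](C)(C)C(C)(C)C | intermediate
9 | mono-cycloadduct: {[4,5-bis(tert-butyldimethylsilyloxy)-2-(4,4,5,5-tetramethyl-1,3,2-dioxaborolan-2-yl)cyclohexa-1,4-dien-1-yl]methyl} [3-(4,4,5,5-tetramethyl-1,3,2-dioxaborolan-2-yl)prop-2-yn-1-yl] ether | CC1(C)OB(C#CCOCC2=C(B3OC(C)(C)C(C)(C)O3)CC(O[Si](C)(C)C(C)(C)C)=C(O[Si](C)(C)C(C)(C)C)C2)OC1(C)C | intermediate (not isolated)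
10 | bis{[4,5-bis(tert-butyldimethylsilyloxy)-2-(4,4,5,5-tetramethyl-1,3,2-dioxaborolan-2-yl)cyclohexa-1,4-dien-1-yl]methyl} ether | O(CC1=C(B2OC(C)(C)C(C)(C)O2)CC(O[Si](C)(C)C(C)(C)C)=C(O[Si](C)(C)C(C)(C)C)C1)CC1=C(B2OC(C)(C)C(C)(C)O2)CC(O[Si](C)(C)C(C)(C)C)=C(O[Si](C)(C)C(C)(C)C)C1 | intermediate
11 | bis[4,5-bis(tert-butyldimethylsilyloxy)-2-(4,4,5,5-tetramethyl-1,3,2-dioxaborolan-2-yl)benzyl] ether | O(Cc1cc(O[Si](C)(C)C(C)(C)C)c(O[Si](C)(C)C(C)(C)C)cc1B2OC(C)(C)C(C)(C)O2)Cc1cc(O[Si](C)(C)C(C)(C)C)c(O[Si](C)(C)C(C)(C)C)cc1B2OC(C)(C)C(C)(C)O2 | intermediate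
12 | N-bromosuccinimide | O=C1CCC(=O)N1Br | starting material
13 | bis[2-bromo-4,5-bis(tert-butyldimethylsilyloxy)benzyl] ether | O(Cc1cc(O[Si](C)(C)C(C)(C)C)c(O[Si](C)(C)C(C)(C)C)cc1Br)Cc1cc(O[Si](C)(C)C(C)(C)C)c(O[Si](C)(C)C(C)(C)C)cc1Br | intermediate
14 | 1,2-dibromo-1,1,2,2-tetrachloroethane | ClC(Cl)(Br)C(Cl)(Cl)Br | starting material
15 | bis[2-bromo-3-lithio-4,5-bis(tert-butyldimethylsilyloxy)benzyl] ether | O(Cc1cc(O[Si](C)(C)C(C)(C)C)c(O[Si](C)(C)C(C)(C)C)c([Li])c1Br)Cc1cc(O[Si](C)(C)C(C)(C)C)c(O[Si](C)(C)C(C)(C)C)c([Li])c1Br | intermediate (not isolated)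
16 | bis[2,3-dibromo-4,5-bis(tert-butyldimethylsilyloxy)benzyl] ether | O(Cc1cc(O[Si](C)(C)C(C)(C)C)c(O[Si](C)(C)C(C)(C)C)c(Br)c1Br)Cc1cc(O[Si](C)(C)C(C)(C)C)c(O[Si](C)(C)C(C)(C)C)c(Br)c1Br | intermediate
17 | bis(2,3-dibromo-4,5-dihydroxybenzyl) ether | Oc1cc(COCc2cc(O)c(O)c(Br)c2Br)c(Br)c(Br)c1O | target

**Step count.** Total: 7 steps. Longest linear sequence: 6 steps (1, 3, 4, 5, 6, 7; equally 2, 3, 4, 5, 6, 7).

**Steps most likely to fail**

Step 3. The two alkynes of 5 sit in a 1,6-relationship, so both may bind one cobalt centre and couple oxidatively to a bicyclic metallacycle. That would divert material into [2+2+2]-type products and oligomers. The second cycloaddition may also stall after the first ring, and ZnI2 may slowly strip silicon from the diene. The fallback builds one ring at a time from a mono-alkyne, so that no diyne meets cobalt, and forms the central ether afterwards. It sets out from diene 8 and borate ester 2 and returns at 13.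
- Purchased tert-butyldimethyl(prop-2-yn-1-yloxy)silane F1 would be deprotonated with n-BuLi to its lithium acetylide F2, which adds to 2 to give the lithium borate F3; anhydrous HCl should release the alkynyl boronate F4.
- Cycloaddition of F4 with 8 under the conditions of step 3 should give the single-ring cyclohexadiene F5.
- DDQ should aromatise it to the aryl boronate F6, and 12 should convert this to the aryl bromide F7.
- AcOH/THF/H2O should remove only the primary benzylic silyl ether, giving the benzyl alcohol F8.
- Half of F8 would be converted to the benzyl bromide F9 with CBr4/PPh3 (Appel reaction).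
- Ag2O-promoted Williamson etherification of F8 with F9 in CH2Cl2 should give 13, from which step 6 continues.

Step 6. The bulky silyloxy group neither coordinates lithium nor leaves much room, so deprotonation at C3 may be incomplete. The 2-bromoaryllithium may lose LiBr to an aryne, the neighbouring silyl group may shift from oxygen to carbon, or a benzylic hydrogen may be removed and trigger a Wittig rearrangement. The fallback replaces silicon on oxygen by a true directing group. It sets out from 13 and returns at target 17.
- Bu4NF/AcOH should free the tetraphenol bis(2-bromo-4,5-dihydroxybenzyl) ether F10.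
- MOMCl/i-Pr2NEt should give the tetrakis(methoxymethyl) ether F11.
- LiN(i-Pr)2 at -78 °C, guided to C3 by bromine and the chelating acetal oxygen, should give the dilithio species F12, which 14 converts to the tetrabromide F13.
- ZnBr2/n-PrSH in CH2Cl2 should remove the four acetals under aprotic conditions to give 17.

Step 5. Electrophilic bromine may also enter at ring C–H positions, may attack C1 with loss of the benzylic arm, or the hindered pinacol boronate may react too slowly. The fallback replaces electrophilic substitution by a metal-mediated pathway. It sets out from 11 and returns at 13. Treatment with CuBr2 (3 equiv per boron) in THF/MeOH/H2O at 60–80 °C should pass the aryl group from boron to copper and form the C–Br bond at the metal, so that no free electrophilic bromine meets the ring. No new compound arises.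

**Further compounds**

F1 | step 3 | tert-butyldimethyl(prop-2-yn-1-yloxy)silane (purchased) | C#CCO[Si](C)(C)C(C)(C)C
F2 | step 3 | [3-(tert-butyldimethylsilyloxy)prop-1-yn-1-yl]lithium | [Li]C#CCO[Si](C)(C)C(C)(C)C
F3 | step 3 | lithium [3-(tert-butyldimethylsilyloxy)prop-1-yn-1-yl](isopropoxy)(pinacolato)borate | [Li+].CC(C)O[B-]1(C#CCO[Si](C)(C)C(C)(C)C)OC(C)(C)C(C)(C)O1
F4 | step 3 | tert-butyldimethyl{[3-(4,4,5,5-tetramethyl-1,3,2-dioxaborolan-2-yl)prop-2-yn-1-yl]oxy}silane | CC(C)(C)[Si](C)(C)OCC#CB1OC(C)(C)C(C)(C)O1
F5 | step 3 | tert-butyl{[4,5-bis(tert-butyldimethylsilyloxy)-2-(4,4,5,5-tetramethyl-1,3,2-dioxaborolan-2-yl)cyclohexa-1,4-dien-1-yl]methoxy}dimethylsilane | CC(C)(C)[Si](C)(C)OCC1=C(B2OC(C)(C)C(C)(C)O2)CC(O[Si](C)(C)C(C)(C)C)=C(O[Si](C)(C)C(C)(C)C)C1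
F6 | step 3 | tert-butyl{[4,5-bis(tert-butyldimethylsilyloxy)-2-(4,4,5,5-tetramethyl-1,3,2-dioxaborolan-2-yl)benzyl]oxy}dimethylsilane | CC(C)(C)[Si](C)(C)OCc1cc(O[Si](C)(C)C(C)(C)C)c(O[Si](C)(C)C(C)(C)C)cc1B2OC(C)(C)C(C)(C)O2
F7 | step 3 | {[2-bromo-4,5-bis(tert-butyldimethylsilyloxy)benzyl]oxy}(tert-butyl)dimethylsilane | CC(C)(C)[Si](C)(C)OCc1cc(O[Si](C)(C)C(C)(C)C)c(O[Si](C)(C)C(C)(C)C)cc1Br
F8 | step 3 | [2-bromo-4,5-bis(tert-butyldimethylsilyloxy)phenyl]methanol | OCc1cc(O[Si](C)(C)C(C)(C)C)c(O[Si](C)(C)C(C)(C)C)cc1Br
F9 | step 3 | 1-bromo-2-(bromomethyl)-4,5-bis(tert-butyldimethylsilyloxy)benzene | BrCc1cc(O[Si](C)(C)C(C)(C)C)c(O[Si](C)(C)C(C)(C)C)cc1Br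
F10 | step 6 | bis(2-bromo-4,5-dihydroxybenzyl) ether | Oc1cc(COCc2cc(O)c(O)cc2Br)c(Br)cc1O
F11 | step 6 | bis[2-bromo-4,5-bis(methoxymethoxy)benzyl] ether | COCOc1cc(COCc2cc(OCOC)c(OCOC)cc2Br)c(Br)cc1OCOC
F12 | step 6 | bis[2-bromo-3-lithio-4,5-bis(methoxymethoxy)benzyl] ether | COCOc1cc(COCc2cc(OCOC)c(OCOC)c([Li])c2Br)c(Br)c([Li])c1OCOC
F13 | step 6 | bis[2,3-dibromo-4,5-bis(methoxymethoxy)benzyl] ether | COCOc1cc(COCc2cc(OCOC)c(OCOC)c(Br)c2Br)c(Br)c(Br)c1OCOC
F0 | step 5 | none | none
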